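**Strategy.** The route rests on cutting the bond between C1 of guaiacyl ring B and the benzylic CH2 on C3 of the butanetriol chain. That CH2 is β to C4, so with C4 held as a carboxylic acid it can enter as a plain methyl group. Carboxylate-directed palladium catalysis turns a C–H bond of this methyl into the aryl–CH2 bond and joins ring B to a fragment that already carries both stereocentres, ring A and all chain carbons. The precursor is a 2-benzyl-3-methylmalic acid, built from (R)-malate by two stereocontrolled enolate alkylations, with its α-hydroxy acid end tied up as a pivalaldehyde acetal; the fully substituted C2 blocks the other β-position.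

Key step: step 7

Remark: C1–C4 are the carbons of the butane-1,2,4-triol chain of the target; ring A is the guaiacyl ring of the benzyl group on C2 and ring B that of the benzyl group on C3. Compounds 1, 6 and 10 are taken as commercial.

**Step 1**
Reactants: 1 dimethyl (R)-malate
Product: 3 dimethyl (2R,3S)-2-hydroxy-3-methylbutanedioate, via dilithium alkoxide enolate 2 (not isolated)
Conditions: LiN(SiMe3)2 (2.2 equiv), THF, −78 to −20 °C; MeI, −78 to 0 °C; then 1 M HCl
Reagents that add atoms: iodomethane, CI
Why: Frater–Seebach alkylation, in which the lithium-bridged chelate of dianion 2 exposes the enolate face anti to the C2 ester group, so methyl should enter 2,3-anti and set C3 as S while C2 is untouched.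

**Step 2**
Reactants: 3 dimethyl (2R,3S)-2-hydroxy-3-methylbutanedioate
Product: 4 (2R,3S)-2-hydroxy-3-methylbutanedioic acid
Conditions: KOH (2.5 equiv), H2O–MeOH, 0 °C to rt; then HCl to pH 1, extraction with EtOAc
Reagents that add atoms: potassium hydroxide, [K+].[OH-]
Why: Saponification of both methyl esters under mild base, where the carboxylates formed protect C3 from enolisation, should give the diacid with both stereocentres intact.

**Step 3**
Reactants: 4 (2R,3S)-2-hydroxy-3-methylbutanedioic acid
Product: 5 (2S)-2-[(2R,4R)-2-tert-butyl-5-oxo-1,3-dioxolan-4-yl]propanoic acid (cis acetal)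
Conditions: t-BuCHO, TsOH·H2O (cat.), H2SO4 (cat.), pentane, reflux, water separator; crystallisation
Reagents that add atoms: pivalaldehyde, CC(C)(C)C=O
Why: Acid-catalysed acetalisation of the α-hydroxy acid unit should close the five-membered 1,3-dioxolan-4-one in preference to the six-membered ring with the β-carboxyl, and under equilibrating conditions the new acetal centre (2R) is set by the ring carbon so that tert-butyl and side chain are cis.

**Step 4**
Reactants: 6 [4-(benzyloxy)-3-methoxyphenyl]methanol
Product: 7 1-(benzyloxy)-4-(bromomethyl)-2-methoxybenzene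
Conditions: PBr3 (0.4 equiv), Et2O, 0 °C; used directly
Reagents that add atoms: phosphorus tribromide, BrP(Br)Br
Why: Conversion of a primary benzylic alcohol into the bromide by SN2 displacement on its phosphite ester is routine for this electron-rich system.

**Step 5**
Reactants: 5 (2S)-2-[(2R,4R)-2-tert-butyl-5-oxo-1,3-dioxolan-4-yl]propanoic acid; 7 1-(benzyloxy)-4-(bromomethyl)-2-methoxybenzene
Product: 9 (2S)-2-[(2R,4R)-4-{[4-(benzyloxy)-3-methoxyphenyl]methyl}-2-tert-butyl-5-oxo-1,3-dioxolan-4-yl]propanoic acid, via dilithium carboxylate enolate 8 (not isolated)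
Conditions: LiN(SiMe3)2 (2.2 equiv), THF, −78 °C; 7, −78 to −20 °C; then 1 M HCl
Reagents that add atoms: none
Why: Enolate alkylation under self-regeneration of stereocentres, in which the tert-butyl group on the acetal carbon blocks one face of the planar enolate 8 so that the benzyl bromide should enter trans to it, taking the place of the former hydrogen and setting the quaternary carbon as R, while the carboxylate protects the side-chain α-carbon from deprotonation.

**Step 6**
Reactants: 10 4-iodo-2-methoxyphenol
Product: 11 1-(benzyloxy)-4-iodo-2-methoxybenzene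
Conditions: BnBr, K2CO3, acetone, reflux
Reagents that add atoms: benzyl bromide, BrCc1ccccc1
Why: Williamson ether synthesis on the phenoxide masks the oxidisable phenol for the silver-containing key step.

**Step 7**
Reactants: 9 (2S)-2-[(2R,4R)-4-{[4-(benzyloxy)-3-methoxyphenyl]methyl}-2-tert-butyl-5-oxo-1,3-dioxolan-4-yl]propanoic acid; 11 1-(benzyloxy)-4-iodo-2-methoxybenzene
Product: 13 (2S)-3-[4-(benzyloxy)-3-methoxyphenyl]-2-[(2R,4R)-4-{[4-(benzyloxy)-3-methoxyphenyl]methyl}-2-tert-butyl-5-oxo-1,3-dioxolan-4-yl]propanoic acid, via five-membered palladacycle 12 (not isolated)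
Conditions: Pd(OAc)2 (10 mol%), N-acetyl-β-alanine (20 mol%), Ag2CO3 (1.5 equiv), K2HPO4 (1 equiv), 11 (2 equiv), (CF3)2CHOH, 90 °C, sealed tube
Reagents that add atoms: none
Why: Carboxylate-directed β-C(sp3)–H arylation, in which the carboxylate of 9 binds divalent palladium and concerted metalation–deprotonation of the methyl group gives palladacycle 12, its five-membered ring being closed by cyclometalation. Oxidative addition of aryl iodide 11 to tetravalent palladium and C(sp3)–C(sp2) reductive elimination then form the aryl–CH2 bond, while Ag2CO3 takes up iodide and regenerates the divalent palladium carboxylate. The closest known reaction type is the ligand-enabled β-methyl arylation of free aliphatic carboxylic acids bearing an α-hydrogen with aryl iodides. No ring of the product is closed and no stereocentre is made; only the methyl C–H is cleaved, so the S configuration of the adjacent carbon should be retained. The step needs site selectivity and mono-arylation: the other β-carbon is the fully substituted dioxolanone carbon, the benzylic CH2 of ring A is γ and would need a six-membered palladacycle, and the CH2 formed is too hindered for a second arylation. The quaternary carbon next to the dioxolanone carbonyl should also slow attack of the carboxylate on that ester.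

**Step 8**
Reactants: 13 (2S)-3-[4-(benzyloxy)-3-methoxyphenyl]-2-[(2R,4R)-4-{[4-(benzyloxy)-3-methoxyphenyl]methyl}-2-tert-butyl-5-oxo-1,3-dioxolan-4-yl]propanoic acid
Product: 14 (2R,3R)-2,3-bis{[4-(benzyloxy)-3-methoxyphenyl]methyl}butane-1,2,4-triol
Conditions: LiAlH4 (6 equiv), THF, 0 °C to reflux; then H2O
Reagents that add atoms: none
Why: LiAlH4 should reduce the carboxylic acid and the dioxolanone carbonyl to the two primary alcohols, the acetal falling apart to release the tertiary alcohol, without touching the stereocentres or the benzyl ethers.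

**Step 9**
Reactants: 14 (2R,3R)-2,3-bis{[4-(benzyloxy)-3-methoxyphenyl]methyl}butane-1,2,4-triol
Product: 15 (2R,3R)-2,3-bis[(4-hydroxy-3-methoxyphenyl)methyl]butane-1,2,4-triol
Conditions: H2 (1 atm), 10% Pd/C, EtOAc–EtOH, rt
Reagents that add atoms: none
Why: Hydrogenolysis of the two aryl benzyl ethers over palladium on carbon should free both phenols, and the tertiary alcohol is not benzylic and should survive.

**Compound list**
1 | dimethyl (R)-malate | COC(=O)[C@H](O)CC(=O)OC | starting material
2 | dilithium alkoxide enolate of 1 | COC(=O)[C@H]([O-])/C=C(\[O-])OC.[Li+].[Li+] | intermediate (not isolated)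
3 | dimethyl (2R,3S)-2-hydroxy-3-methylbutanedioate | COC(=O)[C@H](O)[C@H](C)C(=O)OC | intermediate
4 | (2R,3S)-2-hydroxy-3-methylbutanedioic acid | OC(=O)[C@H](O)[C@H](C)C(O)=O | intermediate
5 | (2S)-2-[(2R,4R)-2-tert-butyl-5-oxo-1,3-dioxolan-4-yl]propanoic acid | CC(C)(C)[C@@H]1O[C@H]([C@H](C)C(O)=O)C(=O)O1 | intermediate
6 | [4-(benzyloxy)-3-methoxyphenyl]methanol | COc1cc(CO)ccc1OCc1ccccc1 | starting material
7 | 1-(benzyloxy)-4-(bromomethyl)-2-methoxybenzene | COc1cc(CBr)ccc1OCc1ccccc1 | intermediate
8 | dilithium carboxylate enolate of 5 | CC(C)(C)[C@@H]1OC(=C([O-])O1)[C@H](C)C([O-])=O.[Li+].[Li+] | intermediate (not isolated)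
9 | (2S)-2-[(2R,4R)-4-{[4-(benzyloxy)-3-methoxyphenyl]methyl}-2-tert-butyl-5-oxo-1,3-dioxolan-4-yl]propanoic acid | CC(C)(C)[C@@H]1O[C@@]([C@H](C)C(O)=O)(Cc2ccc(OCc3ccccc3)c(OC)c2)C(=O)O1 | intermediate
10 | 4-iodo-2-methoxyphenol | COc1cc(I)ccc1O | starting material
11 | 1-(benzyloxy)-4-iodo-2-methoxybenzene | COc1cc(I)ccc1OCc1ccccc1 | intermediate
12 | five-membered palladacycle of 9 (divalent palladium bound to the carboxylate oxygen and the former methyl carbon; other ligands on palladium not shown) | CC(C)(C)[C@@H]1O[C@@]([C@@H]2C[Pd]OC2=O)(Cc2ccc(OCc3ccccc3)c(OC)c2)C(=O)O1 | intermediate (not isolated)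
13 | (2S)-3-[4-(benzyloxy)-3-methoxyphenyl]-2-[(2R,4R)-4-{[4-(benzyloxy)-3-methoxyphenyl]methyl}-2-tert-butyl-5-oxo-1,3-dioxolan-4-yl]propanoic acid | CC(C)(C)[C@@H]1O[C@@]([C@H](Cc2ccc(OCc3ccccc3)c(OC)c2)C(O)=O)(Cc2ccc(OCc3ccccc3)c(OC)c2)C(=O)O1 | intermediate
14 | (2R,3R)-2,3-bis{[4-(benzyloxy)-3-methoxyphenyl]methyl}butane-1,2,4-triol | COc1cc(C[C@H](CO)[C@@](O)(CO)Cc2ccc(OCc3ccccc3)c(OC)c2)ccc1OCc1ccccc1 | intermediate
15 | (2R,3R)-2,3-bis[(4-hydroxy-3-methoxyphenyl)methyl]butane-1,2,4-triol | COc1cc(C[C@H](CO)[C@@](O)(CO)Cc2ccc(O)c(OC)c2)ccc1O | target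

**Count**
Total step count: 9. Longest linear sequence: 7 steps (steps 1, 2, 3, 5, 7, 8, 9).

**Steps most likely to fail**

Step 7. Cyclopalladation directed by the weakly binding carboxylate may be slow at this hindered α-branched acid, and at 90 °C the neighbouring carboxylate may open the dioxolanone. The fallback makes the same bond with a covalently bound bidentate directing group. It sets out from 9, which is converted through its acid chloride ((COCl)2, cat. DMF, then 8-aminoquinoline, pyridine, CH2Cl2) into the N-(quinolin-8-yl)amide of 9 F1. Arylation with 11 (Pd(OAc)2 10 mol%, AgOAc, toluene, 110 °C) should pass through a rigid N,N-chelated palladacycle at the same methyl group and give the arylated N-(quinolin-8-yl)amide F2. Boc2O and DMAP in MeCN then activate the amide as the N-Boc-N-(quinolin-8-yl)amide F3. LiBH4 in THF–MeOH should reduce both the activated amide and the dioxolanone, so the fallback comes back to the route at 14.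

Step 5. The dilithium species 8 may aggregate and alkylate slowly, so that fragmentation of the enolate with loss of pivalaldehyde and O-benzylation of the carboxylate compete. The fallback alkylates a soluble mono-anion instead. It sets out from 5, which is esterified (allyl bromide, KHCO3, DMF) to the allyl ester of 5 F4. Deprotonation with LiN(SiMe3)2 (1.1 equiv, THF, −78 °C) and addition of 7 should give, under the same acetal control, the allyl ester of 9 F5. Allyl transfer to morpholine with Pd(PPh3)4 (cat.) in THF frees the acid, and the fallback comes back at 9.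

Step 3. Hot acid may equilibrate the acetal towards the trans isomer or the six-membered dioxanone and may partly epimerise the ring carbon, which would erode the facial control of step 5. The fallback forms the acetal under kinetic control by silyl transfer. It sets out from 4, which is persilylated (Me3SiCl, Et3N, CH2Cl2) to bis(trimethylsilyl) (2R,3S)-3-methyl-2-(trimethylsilyloxy)butanedioate F6. Pivalaldehyde with Me3SiOTf (cat.) in CH2Cl2 at −25 °C should close the cis-dioxolanone with loss of the two silyl groups of the α-hydroxy acid unit; aqueous work-up cleaves the remaining silyl ester, and the fallback comes back at 5.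

**Further compounds**
F1 | step 7 | (2S)-2-[(2R,4R)-4-{[4-(benzyloxy)-3-methoxyphenyl]methyl}-2-tert-butyl-5-oxo-1,3-dioxolan-4-yl]-N-(quinolin-8-yl)propanamide | CC(C)(C)[C@@H]1O[C@@]([C@H](C)C(=O)Nc2cccc3cccnc23)(Cc2ccc(OCc3ccccc3)c(OC)c2)C(=O)O1
F2 | step 7 | (2S)-3-[4-(benzyloxy)-3-methoxyphenyl]-2-[(2R,4R)-4-{[4-(benzyloxy)-3-methoxyphenyl]methyl}-2-tert-butyl-5-oxo-1,3-dioxolan-4-yl]-N-(quinolin-8-yl)propanamide | CC(C)(C)[C@@H]1O[C@@]([C@H](Cc2ccc(OCc3ccccc3)c(OC)c2)C(=O)Nc2cccc3cccnc23)(Cc2ccc(OCc3ccccc3)c(OC)c2)C(=O)O1
F3 | step 7 | tert-butyl N-{(2S)-3-[4-(benzyloxy)-3-methoxyphenyl]-2-[(2R,4R)-4-{[4-(benzyloxy)-3-methoxyphenyl]methyl}-2-tert-butyl-5-oxo-1,3-dioxolan-4-yl]propanoyl}-N-(quinolin-8-yl)carbamate | CC(C)(C)[C@@H]1O[C@@]([C@H](Cc2ccc(OCc3ccccc3)c(OC)c2)C(=O)N(C(=O)OC(C)(C)C)c2cccc3cccnc23)(Cc2ccc(OCc3ccccc3)c(OC)c2)C(=O)O1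
F4 | step 5 | prop-2-en-1-yl (2S)-2-[(2R,4R)-2-tert-butyl-5-oxo-1,3-dioxolan-4-yl]propanoate | CC(C)(C)[C@@H]1O[C@H]([C@H](C)C(=O)OCC=C)C(=O)O1
F5 | step 5 | prop-2-en-1-yl (2S)-2-[(2R,4R)-4-{[4-(benzyloxy)-3-methoxyphenyl]methyl}-2-tert-butyl-5-oxo-1,3-dioxolan-4-yl]propanoate | CC(C)(C)[C@@H]1O[C@@]([C@H](C)C(=O)OCC=C)(Cc2ccc(OCc3ccccc3)c(OC)c2)C(=O)O1
F6 | step 3 | bis(trimethylsilyl) (2R,3S)-3-methyl-2-(trimethylsilyloxy)butanedioate | C[Si](C)(C)OC(=O)[C@H](O[Si](C)(C)C)[C@H](C)C(=O)O[Si](C)(C)C
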